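All runs are calculated for an exercise, and the scatter is random.

**Early readings.** Early in the dusk run, at 0.333 min, I read X at 14.2 % and E at 0.5 %. At 4.00 min the two together came to 8.20 % of the charge, and the missing 91.8 % was far more than the Q of dusk, 0.860 % of the X charged, could bind, so I took the missing X in dusk to sit in D.

| setting | dusk | midnight | winter | amber | green | grey | violet | ochre |
|---|---|---|---|---|---|---|---|---|
| X | 0.10 M (in portions, 2) | 0.10 M (in portions, 2) | 0.10 M (in portions, 2) | 0.10 M (in portions, 2) | 0.10 M (in portions, 2) | 0.10 M (in portions, 2) | 0.10 M (in portions, 2) | 0.10 M (in portions, 2) |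
| Q | 0.86 mM | 11 mM | 93 mM | 1.2 mM | 3.0 mM | 10 mM | 30 mM | 100 mM |
| remark | run made earlier; portions every 80 s | run made earlier; portions every 80 s | run made earlier; portions every 80 s | the portions of X follow each other after 80 s, the first at the start | the portions of X follow each other after 80 s, the first at the start | the portions of X follow each other after 80 s, the first at the start | the portions of X follow each other after 80 s, the first at the start | the portions of X follow each other after 80 s, the first at the start |
| time |  |  |  | 4.0 min | 4.0 min | 4.0 min | 4.0 min | 4.0 min |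

| run | time / min | E / % | X / % |
|---|---|---|---|
| dusk | 0.333 | 0.5 | 14.2 |
| dusk | 1.00 | 1.5 | 2.8 |
| dusk | 2.00 | 2.5 | 7.7 |
| dusk | 3.00 | 4.1 | 5.0 |
| dusk | 4.00 | 3.9 | 4.3 |
| midnight | 0.833 | 10.6 | 1.6 |
| midnight | 1.50 | 14.2 | 24.0 |
| midnight | 2.50 | 21.2 | 2.8 |
| midnight | 3.00 | 23.0 | 2.9 |
| midnight | 4.00 | 25.0 | 3.3 |
| winter | 0.333 | 10.2 | 0.2 |
| winter | 0.667 | 9.7 | 0 |
| winter | 1.00 | 8.8 | 0.2 |
| winter | 2.00 | 24.7 | 0.4 |
| winter | 4.00 | 23.6 | 0.1 |

(standard deviation of a reading: 0.3 percentage points)

* amount of E at the end, in percent of the X charged for amber, green, grey, violet, ochre, in this order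
* how that number moves from the first to the last of them (falls, then rises / hardly changes / falls all the way / rises all the way / rises, then falls)

- on the list of suspects stand: X + Q -> G; G <-> L; L <-> Q + E; X <-> D; L -> J
- "hardly changes" means that all values lie within two and a half points (for a concentration: within two and a half percent of the largest)

**The carried count.** I carried one number, T, which dusk's last reading put at 4.53 turns, with the scatter of that reading on it: the E made by the end of the run per Q charged, the turnover number. Midnight's 2.27 was half of it at a Q charge 12.8 times higher, so I treated E as T times the Q charge and the drift of T as a small correction, which I dropped between close neighbours.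

**For the next shift.** Amber lay beside dusk and grey beside midnight, so I expected E at 4.0 min to stand at 5.44 % in amber and 22.7 % in grey. I asked that nobody change the spacing of 80 s or stop early, since T was read at those settings and at that time: midnight's E still rose from 23.0 % to 25.0 % between 3.00 min and 4.00 min. Winter's T of 0.254 showed that T did not hold across the gap from midnight, so I did not carry it to violet.

**The forecast.** The forecast gave 5.5 %, 11 %, 25 %, 30 % and 23.5 %, a row that rises, then falls, holding that “high Q is needed to capture X”. For grey its figure stood higher than mine.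

**The result.** The flasks gave 5.51 %, 11.3 %, 23.8 %, 34.3 % and 22.1 %, a row that rises, then falls.

    X + Q → G (k = 3.90 M⁻¹ s⁻¹)
    G ⇌ L (K = 1.20, k = 0.180 s⁻¹)
    L ⇌ Q + E (K = 0.0370 M, k = 0.350 s⁻¹)
    X ⇌ D (K = 19.0, k = 0.0650 s⁻¹)
    L → J (k = 0.00500 s⁻¹)

**The turns again.** At 4.00 min amber held D at 89.5 % of the X charged. Amber ran 4.59 turns against dusk's 4.53, and grey ran 2.38 against midnight's 2.27.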